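**Retrosynthetic overview**
- Enone C=C: Claisen–Schmidt disconnection to an (S)-6-acetyl-5,8-dihydroxy-2H-chromene and 4-hydroxybenzaldehyde; ring B arrives intact in the last step.
- Pyran ring: the O1–C2 bond is opened to a vinyl ortho-quinone methide, the tautomer of a 3-(7-hydroxygeranyl)-2-hydroxy-1,4-benzoquinone. Forward, oxidation, tautomerisation and oxa-6π electrocyclisation under a chiral phosphoric acid close the ring and set C2 (S) in one operation.
- Quinone ← hydroxyhydroquinone: aryl–CH2 bond cut to 2',4',5'-trihydroxyacetophenone and (E)-7-hydroxygeranyl bromide (phenoxide C-alkylation).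
- Bromide ← geraniol, by hydration of the distal olefin and allylic OH → Br exchange.
- Ring order: ring A (benzene) is bought; the pyran ring is the only ring made (fourth step); ring B is bought and attached in the fifth step.

Assumption: 2',4',5'-trihydroxyacetophenone is taken as purchasable, and the sense of induction of the chiral acid in the ring-forming step cannot be predicted with certainty, so the catalyst antipode that gives the (S)-chromene is fixed by a first small run with chiral HPLC/ECD assay (written below as the (R)-acid).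

**Step 1**
Reactants: 1 geraniol
Product: 3 (E)-3,7-dimethyloct-2-ene-1,7-diol, via organomercurial acetate 2 (not isolated)
Conditions: Hg(OAc)2 (1.0 equiv), THF–H2O (1:1), 0 °C → rt; then 3 M NaOH, NaBH4, 0 °C
Reagents that add atoms: water, O
Why: Oxymercuration–demercuration (Markovnikov hydration); the electron-rich distal 6,7-olefin is mercurated far faster than the 2,3-olefin, which is deactivated by the allylic oxygen, and NaBH4 replaces C–Hg by C–H, so no stereocentre remains.

**Step 2**
Reactants: 3 (E)-3,7-dimethyloct-2-ene-1,7-diol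
Product: 5 (E)-8-bromo-2,6-dimethyloct-6-en-2-ol, via allylic mesylate 4 (not isolated)
Conditions: MsCl, Et3N, THF, −40 °C; then LiBr, THF, 0 °C
Reagents that add atoms: lithium bromide, [Li+].[Br-]
Why: Sulfonylation at low temperature takes only the primary allylic hydroxyl (the tertiary one is too hindered), and SN2 displacement of the mesylate by bromide keeps the E olefin.

**Step 3**
Reactants: 5 (E)-8-bromo-2,6-dimethyloct-6-en-2-ol; 6 1-(2,4,5-trihydroxyphenyl)ethan-1-one (2 equiv)
Product: 7 1-{2,4,5-trihydroxy-3-[(E)-7-hydroxy-3,7-dimethyloct-2-en-1-yl]phenyl}ethan-1-one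
Conditions: KOH (1.1 equiv based on 6), degassed H2O–THF, 0 °C → rt, Ar
Reagents that add atoms: none
Why: Phenoxide C-alkylation: the 4-phenoxide (most acidic OH, para to acetyl) is hydrogen-bonded at oxygen in water and reacts through its only free ortho carbon, C3, flanked by two oxygens (C5 is blocked), by SN2 at the primary allylic carbon with the E geometry kept; 30–40% is expected.

**Step 4**
Reactants: 7 1-{2,4,5-trihydroxy-3-[(E)-7-hydroxy-3,7-dimethyloct-2-en-1-yl]phenyl}ethan-1-one
Product: 10 1-[(2S)-5,8-dihydroxy-2-(4-hydroxy-4-methylpentyl)-2-methyl-2H-chromen-6-yl]ethan-1-one, via hydroxyquinone 8 (not isolated), via vinyl ortho-quinone methide 9 (not isolated)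
Conditions: Ag2O (1.2 equiv), MgSO4, CH2Cl2, 0 °C, Ar; filter through Celite; then (R)-3,3'-bis(2,4,6-triisopropylphenyl)-1,1'-binaphthyl-2,2'-diyl hydrogen phosphate [(R)-TRIP, 10 mol%], 4 Å MS, toluene–CH2Cl2, −20 °C → rt, dark
Reagents that add atoms: none
Why: Proposed new method: Ag2O dehydrogenates the hydroxyhydroquinone to hydroxyquinone 8 (standard); the chiral phosphoric acid then acts as a proton shuttle (phosphoryl oxygen removes the vinylogous benzylic C–H, P–OH protonates the remote quinone oxygen) to give vinyl ortho-quinone methide 9, held by two hydrogen bonds (P–OH to the C4 carbonyl oxygen, C5–OH to P=O) at the oxygen that closes. The disrotatory oxa-6π electrocyclisation of the (E)-configured oxatriene then runs inside the chiral pocket, which selects one helical sense and so sets C2 as (S). Closure goes through the free C4 oxygen and not the acetyl-chelated C2 oxygen, as in DDQ cyclisations of 3-prenyl-2,4-dihydroxyaryl ketones. The closest known reaction types are the amine- or heat-promoted isomerisation of prenylquinones to chromenols (racemic) and chiral phosphoric acid or N-triflylphosphoramide control of ring closures of ortho-quinone methides and hydroxyaryl allyl cations to 2,2-disubstituted 2H-chromenes.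

**Step 5**
Reactants: 10 1-[(2S)-5,8-dihydroxy-2-(4-hydroxy-4-methylpentyl)-2-methyl-2H-chromen-6-yl]ethan-1-one; 11 4-hydroxybenzaldehyde
Product: 13 (E)-1-[(2S)-5,8-dihydroxy-2-(4-hydroxy-4-methylpentyl)-2-methyl-2H-chromen-6-yl]-3-(4-hydroxyphenyl)prop-2-en-1-one, via aldol adduct 12 (not isolated)
Conditions: LiN(SiMe3)2 (6.5 equiv in all; 4.5 on 10, 1.1 on 11 before mixing), THF, −78 °C → rt, 24 h, Ar, dark; 1 M HCl quench, 0 °C
Reagents that add atoms: none
Why: Claisen–Schmidt aldol condensation through the lithium polyanion: all OH groups and the methyl ketone are deprotonated, the enolate adds to the aldehyde and the aldolate loses hydroxide (E1cB) to the thermodynamic (E)-enone; the quaternary C2 has no acidic hydrogen and is untouched.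

**Compound list**
1 | geraniol, (E)-3,7-dimethylocta-2,6-dien-1-ol | CC(C)=CCC/C(C)=C/CO | starting material
2 | (E)-6-(acetoxymercurio)-3,7-dimethyloct-2-ene-1,7-diol (racemic at C6) | CC(C)(O)C([Hg]OC(C)=O)CC/C(C)=C/CO | intermediate
3 | (E)-3,7-dimethyloct-2-ene-1,7-diol | CC(C)(O)CCC/C(C)=C/CO | intermediate
4 | (E)-7-hydroxy-3,7-dimethyloct-2-en-1-yl methanesulfonate | CC(C)(O)CCC/C(C)=C/COS(C)(=O)=O | intermediate
5 | (E)-8-bromo-2,6-dimethyloct-6-en-2-ol | CC(C)(O)CCC/C(C)=C/CBr | intermediate
6 | 1-(2,4,5-trihydroxyphenyl)ethan-1-one | CC(=O)c1cc(O)c(O)cc1O | starting material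
7 | 1-{2,4,5-trihydroxy-3-[(E)-7-hydroxy-3,7-dimethyloct-2-en-1-yl]phenyl}ethan-1-one | CC(=O)c1cc(O)c(O)c(C/C=C(\C)CCCC(C)(C)O)c1O | intermediate
8 | 5-acetyl-2-hydroxy-3-[(E)-7-hydroxy-3,7-dimethyloct-2-en-1-yl]-1,4-benzoquinone | CC(=O)C1=CC(=O)C(O)=C(C/C=C(\C)CCCC(C)(C)O)C1=O | intermediate
9 | (6Z)-4-acetyl-2,5-dihydroxy-6-[(2E)-7-hydroxy-3,7-dimethyloct-2-en-1-ylidene]cyclohexa-2,4-dien-1-one | CC(=O)C1=C(O)/C(=C/C=C(\C)CCCC(C)(C)O)C(=O)C(O)=C1 | intermediate
10 | 1-[(2S)-5,8-dihydroxy-2-(4-hydroxy-4-methylpentyl)-2-methyl-2H-chromen-6-yl]ethan-1-one | CC(C)(O)CCC[C@@]1(C)C=Cc2c(O)c(C(C)=O)cc(O)c2O1 | intermediate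
11 | 4-hydroxybenzaldehyde | O=Cc1ccc(O)cc1 | starting material
12 | 1-[(2S)-5,8-dihydroxy-2-(4-hydroxy-4-methylpentyl)-2-methyl-2H-chromen-6-yl]-3-hydroxy-3-(4-hydroxyphenyl)propan-1-one (both carbinol epimers) | CC(C)(O)CCC[C@@]1(C)C=Cc2c(O)c(C(=O)CC(O)c3ccc(O)cc3)cc(O)c2O1 | intermediate
13 | (E)-1-[(2S)-5,8-dihydroxy-2-(4-hydroxy-4-methylpentyl)-2-methyl-2H-chromen-6-yl]-3-(4-hydroxyphenyl)prop-2-en-1-one | CC(C)(O)CCC[C@@]1(C)C=Cc2c(O)c(C(=O)/C=C/c3ccc(O)cc3)cc(O)c2O1 | target

**Totals**
Total steps: 5. Longest linear sequence: 5 (1 → 3 → 5 → 7 → 10 → 13).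

**Steps most likely to fail, with fallbacks**

Step 4 is the riskiest. The enantioselectivity is unproven, and the acidic hydroxyquinone may catalyse its own tautomerisation and give racemic background product. Product hydroquinone and quinone 8 may also exchange redox state; a dithionite wash under argon returns quinone-level material to 10 and 7. Fallback, setting out from 7 and coming back at 10: oxidise 7 with Ag2O as before, then heat the filtrate in pyridine (80 °C, dark, Ar), the classical amine-promoted prenylquinone → chromenol isomerisation. This gives racemic 1-[5,8-dihydroxy-2-(4-hydroxy-4-methylpentyl)-2-methyl-2H-chromen-6-yl]ethan-1-one F2. Preparative chiral SFC (amylose tris(3,5-dimethylphenylcarbamate) phase, CO2–MeOH) then delivers (S)-ketone 10 and sets aside 1-[(2R)-5,8-dihydroxy-2-(4-hydroxy-4-methylpentyl)-2-methyl-2H-chromen-6-yl]ethan-1-one F3, which can be photoracemised through reversible ring opening and recycled.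

Step 3 may suffer from O-alkylation, double alkylation and autoxidation of the hydroxyhydroquinone under base. Fallback, setting out from 5 and coming back at 8: alkylate commercial 2',4'-dihydroxyacetophenone (CC(=O)c1ccc(O)cc1O) with 5 in aqueous KOH, the well-used 3-C-prenylation of resacetophenone, to give 1-{2,4-dihydroxy-3-[(E)-7-hydroxy-3,7-dimethyloct-2-en-1-yl]phenyl}ethan-1-one F1. Teuber oxidation with ON(SO3K)2 (potassium nitrosodisulfonate; KH2PO4 buffer, acetone–H2O, 0 °C) then introduces the C5 oxygen and gives hydroxyquinone 8, which is extracted, dried and taken into the second stage of step 4. No air-sensitive triol is handled under base.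

Step 5 may fail because lithium 4-formylphenoxide is a poor electrophile and the polyanion may be poorly soluble. Fallback, setting out from 10 and coming back at 13: run the same LiN(SiMe3)2 aldol condensation with commercial 4-(tert-butyldimethylsilyloxy)benzaldehyde (O=Cc1ccc(O[Si](C)(C)C(C)(C)C)cc1), whose aldehyde is not deactivated. This gives (E)-1-[(2S)-5,8-dihydroxy-2-(4-hydroxy-4-methylpentyl)-2-methyl-2H-chromen-6-yl]-3-[4-(tert-butyldimethylsilyloxy)phenyl]prop-2-en-1-one F4. Desilylation with Bu4NF–AcOH (THF, 0 °C) is mild enough for the tertiary alcohol and the chromene and gives 13.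

**Further compounds**
F1 | step 3 | 1-{2,4-dihydroxy-3-[(E)-7-hydroxy-3,7-dimethyloct-2-en-1-yl]phenyl}ethan-1-one | CC(=O)c1ccc(O)c(C/C=C(\C)CCCC(C)(C)O)c1O
F2 | step 4 | racemic 1-[5,8-dihydroxy-2-(4-hydroxy-4-methylpentyl)-2-methyl-2H-chromen-6-yl]ethan-1-one | CC(C)(O)CCCC1(C)C=Cc2c(O)c(C(C)=O)cc(O)c2O1
F3 | step 4 | 1-[(2R)-5,8-dihydroxy-2-(4-hydroxy-4-methylpentyl)-2-methyl-2H-chromen-6-yl]ethan-1-one | CC(C)(O)CCC[C@]1(C)C=Cc2c(O)c(C(C)=O)cc(O)c2O1
F4 | step 5 | (E)-1-[(2S)-5,8-dihydroxy-2-(4-hydroxy-4-methylpentyl)-2-methyl-2H-chromen-6-yl]-3-[4-(tert-butyldimethylsilyloxy)phenyl]prop-2-en-1-one | CC(C)(O)CCC[C@@]1(C)C=Cc2c(O)c(C(=O)/C=C/c3ccc(O[Si](C)(C)C(C)(C)C)cc3)cc(O)c2O1
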